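The route rests on cutting the C5–C6 bond, where the spiro carbon C5 joins the β-carbon of the C6=C7–C8=O enone of the six-membered ring. In one operation, cathodic reduction of an N-acyloxyphthalimide expels CO2, creates the tertiary C5 radical and closes the cyclohexenone by 6-endo-dig addition to a tethered ynone, forming the quaternary spiro centre anti to the C1 silyloxy group. The precursor is the phthalimide ester of a 2-silyloxy-4-isopropenylcyclopentane-1-carboxylic acid whose carboxyl-bearing carbon carries a (2S)-4-oxohept-5-yn-2-yl chain; it is assembled from (R)-limonene, crotonaldehyde and propynylmagnesium bromide. Acetoxylation at C9 and senecioylation at C1 finish the synthesis.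

Key step: step 12

Remark 1: spiro[4.5]decane numbering is used for ring atoms throughout (C1 O-bearing, C3 isopropenyl, C5 spiro, C6=C7, C8 C=O, C9, C10 CH3), also for the monocyclic precursors when atoms are discussed.
Remark 2: the ynone side chain must be CH(CH3)CH2C(=O)C≡CCH3, i.e. 4-oxohept-5-yn-2-yl; a 5-oxooct-6-yn-2-yl chain has one CH2 too many and would close a seven-membered ring, so the seven-carbon chain is used.
Remark 3: compounds 8 and 10–16 are drawn as the expected major epimer at the quaternary ring carbon (C5); the minor epimer is carried along because C5 becomes planar in step 12.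

Step 1
Reactants: 1 (R)-limonene
Product: 3 methyl (3R)-6-oxo-3-(prop-1-en-2-yl)heptanoate, via methoxy hydroperoxide 2 (not isolated)
Conditions: O3 (1 equiv, Sudan III end point), NaHCO3, CH2Cl2/MeOH 5:1, −78 °C; then Ac2O, Et3N, CH2Cl2, 0 °C → rt
Reagents that add atoms: ozone, O=[O+][O-]; methanol, CO
Why: Chemoselective ozonolysis with unsymmetrical work-up: ozone takes the electron-rich trisubstituted ring alkene before the 1,1-disubstituted isopropenyl group, methanol traps the aldehyde-side carbonyl oxide as α-methoxy hydroperoxide 2, and Ac2O/Et3N dehydrates it to the methyl ester while the ketone terminus stays; the stereocentre is not touched.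

Step 2
Reactants: 3 methyl (3R)-6-oxo-3-(prop-1-en-2-yl)heptanoate
Product: 4 (3R)-3-(prop-1-en-2-yl)hexanedioic acid
Conditions: Br2, aq. NaOH (NaOBr), 1,4-dioxane/H2O, 0 °C → rt; Na2SO3; HCl to pH 2
Reagents that add atoms: sodium hydroxide, [Na+].[OH-]
Why: Haloform reaction with concurrent ester saponification: in cold, strongly basic hypobromite only the methyl ketone is brominated through its enolate and then cleaved by hydroxide, while the isolated isopropenyl group should be spared because almost no free Br2 or HOBr is present; the stereocentre has no acidic hydrogen.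

Step 3
Reactants: 4 (3R)-3-(prop-1-en-2-yl)hexanedioic acid
Product: 5 diallyl (3R)-3-(prop-1-en-2-yl)hexanedioate
Conditions: allyl bromide, K2CO3, DMF, rt
Reagents that add atoms: allyl bromide, C=CCBr
Why: Carboxylate O-alkylation (SN2) under non-acidic conditions that cannot hydrate or isomerise the isopropenyl group; allyl is chosen because the hindered quaternary ester formed later must be cleaved without hydroxide.

Step 4
Reactants: 5 diallyl (3R)-3-(prop-1-en-2-yl)hexanedioate
Product: 6 allyl (4R)-2-oxo-4-(prop-1-en-2-yl)cyclopentane-1-carboxylate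
Conditions: NaH (1.2 equiv), allyl alcohol (5 mol %), THF, reflux; AcOH, 0 °C
Reagents that add atoms: none
Why: Dieckmann condensation under equilibrating alkoxide conditions, which should funnel to the less hindered β-keto ester enolate (ester carbon remote from the isopropenyl-bearing carbon); any regioisomer is removed by chromatography or left behind in step 5, where it is far more hindered, and the stereocentre is not enolisable.

Step 5
Reactants: 6 allyl (4R)-2-oxo-4-(prop-1-en-2-yl)cyclopentane-1-carboxylate; 7 (E)-but-2-enal
Product: 8 allyl (1R,4R)-2-oxo-1-[(2S)-4-oxobutan-2-yl]-4-(prop-1-en-2-yl)cyclopentane-1-carboxylate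
Conditions: (R)-2-[diphenyl(trimethylsilyloxy)methyl]pyrrolidine (10 mol %), PhCO2H (10 mol %), toluene, 0 °C → rt
Reagents that add atoms: none
Why: Iminium-catalysed Michael addition of a cyclic β-keto ester to an enal (diarylprolinol silyl ether catalysis): the (R)-catalyst shields one face of the (E)-iminium ion so that the β-carbon becomes the (S)-configured C10, while the ring carbon reacts mainly anti to the isopropenyl group; the configuration of that quaternary carbon is immaterial because it is erased in step 12.

Step 6
Reactants: 8 allyl (1R,4R)-2-oxo-1-[(2S)-4-oxobutan-2-yl]-4-(prop-1-en-2-yl)cyclopentane-1-carboxylate; 9 1-propynylmagnesium bromide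
Product: 10 allyl (1R,4R)-1-[(2S,4RS)-4-hydroxyhept-5-yn-2-yl]-2-oxo-4-(prop-1-en-2-yl)cyclopentane-1-carboxylate
Conditions: 9 (1.1 equiv), THF, −78 °C; AcOH quench
Reagents that add atoms: none
Why: Chemoselective Grignard 1,2-addition to the aldehyde at −78 °C, the neopentyl ring ketone and the hindered ester being much slower; the carbinol centre forms without control and is removed in step 8.

Step 7
Reactants: 10 allyl (1R,4R)-1-[(2S,4RS)-4-hydroxyhept-5-yn-2-yl]-2-oxo-4-(prop-1-en-2-yl)cyclopentane-1-carboxylate
Product: 11 allyl (1R,2S,4R)-2-hydroxy-1-[(2S,4RS)-4-hydroxyhept-5-yn-2-yl]-4-(prop-1-en-2-yl)cyclopentane-1-carboxylate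
Conditions: (R)-2-methyl-CBS-oxazaborolidine (0.3 equiv), catecholborane (3 equiv), toluene, −78 → −30 °C; MeOH, then H2O
Reagents that add atoms: none
Why: Corey–Bakshi–Shibata reduction: the (R)-oxazaborolidine distinguishes the quaternary side of the ring ketone from its methylene side and should give the (S)-carbinol (spiro C1, hydroxyl trans to the isopropenyl group) from either epimer of the quaternary carbon, which for the major epimer coincides with the substrate preference (hydride anti to the branched chain); catecholborane leaves the alkenes, the alkyne and the ester alone.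

Step 8
Reactants: 11 allyl (1R,2S,4R)-2-hydroxy-1-[(2S,4RS)-4-hydroxyhept-5-yn-2-yl]-4-(prop-1-en-2-yl)cyclopentane-1-carboxylate
Product: 12 allyl (1R,2S,4R)-2-hydroxy-1-[(2S)-4-oxohept-5-yn-2-yl]-4-(prop-1-en-2-yl)cyclopentane-1-carboxylate
Conditions: activated MnO2 (20 equiv), CH2Cl2, rt
Reagents that add atoms: none
Why: MnO2 oxidation of activated alcohols: only the propargylic carbinol is oxidised and the unactivated ring alcohol is inert, so the ynone appears only after the ring ketone has been reduced (the reverse order would demand reduction of a ketone beside the more reducible ynone).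

Step 9
Reactants: 12 allyl (1R,2S,4R)-2-hydroxy-1-[(2S)-4-oxohept-5-yn-2-yl]-4-(prop-1-en-2-yl)cyclopentane-1-carboxylate
Product: 13 allyl (1R,2S,4R)-2-[(tert-butyldimethylsilyl)oxy]-1-[(2S)-4-oxohept-5-yn-2-yl]-4-(prop-1-en-2-yl)cyclopentane-1-carboxylate
Conditions: TBSOTf, 2,6-lutidine, CH2Cl2, −78 → 0 °C
Reagents that add atoms: tert-butyldimethylsilyl trifluoromethanesulfonate, CC(C)(C)[Si](C)(C)OS(=O)(=O)C(F)(F)F
Why: Silylation with a silyl triflate and a hindered base, as needed for the neopentyl secondary alcohol; at low temperature O-silylation should outrun enolisation of the ynone, and any hemiketal tautomer equilibrates through the open hydroxy ketone.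

Step 10
Reactants: 13 allyl (1R,2S,4R)-2-[(tert-butyldimethylsilyl)oxy]-1-[(2S)-4-oxohept-5-yn-2-yl]-4-(prop-1-en-2-yl)cyclopentane-1-carboxylate
Product: 14 (1R,2S,4R)-2-[(tert-butyldimethylsilyl)oxy]-1-[(2S)-4-oxohept-5-yn-2-yl]-4-(prop-1-en-2-yl)cyclopentane-1-carboxylic acid
Conditions: Pd(PPh3)4 (5 mol %), PhSiH3 (2 equiv), CH2Cl2, rt; pH 4 buffer work-up
Reagents that add atoms: none
Why: Pd(0)-catalysed deallylation (Tsuji–Trost π-allyl formation with hydride capture by the silane) frees the hindered acid under neutral conditions, with no hydroxide or amine that would add to the ynone; the silyl ether and the alkenes are untouched.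

Step 11
Reactants: 14 (1R,2S,4R)-2-[(tert-butyldimethylsilyl)oxy]-1-[(2S)-4-oxohept-5-yn-2-yl]-4-(prop-1-en-2-yl)cyclopentane-1-carboxylic acid; 15 N-hydroxyphthalimide
Product: 16 1,3-dioxoisoindolin-2-yl (1R,2S,4R)-2-[(tert-butyldimethylsilyl)oxy]-1-[(2S)-4-oxohept-5-yn-2-yl]-4-(prop-1-en-2-yl)cyclopentane-1-carboxylate
Conditions: DIC, DMAP (10 mol %), CH2Cl2, 0 °C → rt
Reagents that add atoms: none
Why: Steglich-type carbodiimide coupling to the redox-active N-acyloxyphthalimide; the small, acidic N-hydroxy nucleophile acylates tertiary acids under these conditions and no base strong enough to add it to the ynone is present.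

Step 12
Reactants: 16 1,3-dioxoisoindolin-2-yl (1R,2S,4R)-2-[(tert-butyldimethylsilyl)oxy]-1-[(2S)-4-oxohept-5-yn-2-yl]-4-(prop-1-en-2-yl)cyclopentane-1-carboxylate
Product: 18 (1S,3R,5S,10S)-1-[(tert-butyldimethylsilyl)oxy]-6,10-dimethyl-3-(prop-1-en-2-yl)spiro[4.5]dec-6-en-8-one, via tertiary cyclopentyl radical 17 (not isolated)
Conditions: undivided cell, RVC cathode, Zn anode, n-Bu4NPF6 (0.1 M), (CF3)2CHOH (3 equiv), DMF (0.01 M), controlled potential at the ester wave (ca. −1.4 V vs Ag/AgCl), 2.2 F/mol, rt
Reagents that add atoms: none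
Why: Proposed new method: one-electron cathodic reduction of the phthalimide ester (which is reduced at a less negative potential than a dialkyl ynone) gives a radical anion that fragments to phthalimide anion, CO2 and the tertiary radical 17, planar at C5 so that both C5 epimers of 16 converge; this nucleophilic radical adds to the electrophilic β-carbon C6 of the tethered ynone, and the α-keto vinyl radical is reduced at the cathode and protonated at C7 by the fluoro alcohol to give the enone. The closest known reaction type is the reductive decarboxylative Giese addition of N-acyloxyphthalimides (photoredox, zinc and cathodic variants), but a tertiary radical closing onto a tethered ynone under electrolysis has not been shown. The cyclohexenone ring (C5–C6–C7–C8–C9–C10) closes in the 6-endo-dig mode, preferred over 5-exo attack at C7 because the ketone lies inside the forming ring and polarity directs the radical to the β-carbon. The new stereocentre C5 is controlled by the silyloxy group on the adjacent C1: C6 should bond to the face of the radical anti to OTBS, and the fixed (S)-configuration of C10 then places its methyl syn to C1. The step needs this facial selectivity and reduction of the ester in preference to the ynone; the first is secured by the bulky silyl ether next to the radical centre, the second by holding the potential at the ester wave with a sacrificial zinc anode.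

Step 13
Reactants: 18 (1S,3R,5S,10S)-1-[(tert-butyldimethylsilyl)oxy]-6,10-dimethyl-3-(prop-1-en-2-yl)spiro[4.5]dec-6-en-8-one
Product: 20 (1S,3R,5S,9S,10R)-1-[(tert-butyldimethylsilyl)oxy]-9-hydroxy-6,10-dimethyl-3-(prop-1-en-2-yl)spiro[4.5]dec-6-en-8-one, via sodium dienolate 19 (not isolated)
Conditions: NaHMDS (1.1 equiv), THF, −78 °C; 3-phenyl-2-(phenylsulfonyl)oxaziridine (1.3 equiv), −78 °C; AcOH quench
Reagents that add atoms: 3-phenyl-2-(phenylsulfonyl)oxaziridine, O=S(=O)(c1ccccc1)N1OC1c1ccccc1
Why: Kinetic enolate hydroxylation with an N-sulfonyloxaziridine: deprotonation at −78 °C takes an α′-hydrogen at C9 to give the cross-conjugated dienolate 19, and oxygen is delivered to C9 from the face opposite to the adjacent C10 methyl and the silyloxy-bearing C1 branch, which should give the 9,10-trans (9S) ketol, also the thermodynamically preferred epimer at this enolisable centre; the reagent does not epoxidise the isopropenyl group.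

Step 14
Reactants: 20 (1S,3R,5S,9S,10R)-1-[(tert-butyldimethylsilyl)oxy]-9-hydroxy-6,10-dimethyl-3-(prop-1-en-2-yl)spiro[4.5]dec-6-en-8-one
Product: 21 (1S,3R,5S,9S,10R)-9-(acetyloxy)-1-[(tert-butyldimethylsilyl)oxy]-6,10-dimethyl-3-(prop-1-en-2-yl)spiro[4.5]dec-6-en-8-one
Conditions: Ac2O, pyridine, DMAP (5 mol %), CH2Cl2, 0 °C → rt
Reagents that add atoms: acetic anhydride, CC(=O)OC(C)=O
Why: DMAP-catalysed acylation of the secondary ketol; mild base and low temperature avoid α-ketol rearrangement, and the trans arrangement at C9 is the stable one.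

Step 15
Reactants: 21 (1S,3R,5S,9S,10R)-9-(acetyloxy)-1-[(tert-butyldimethylsilyl)oxy]-6,10-dimethyl-3-(prop-1-en-2-yl)spiro[4.5]dec-6-en-8-one
Product: 22 (1S,3R,5S,9S,10R)-9-(acetyloxy)-1-hydroxy-6,10-dimethyl-3-(prop-1-en-2-yl)spiro[4.5]dec-6-en-8-one
Conditions: HF·pyridine, excess pyridine, THF, 0 °C → rt
Reagents that add atoms: none
Why: Fluoride-driven desilylation (Si–F bond formation) under buffered, weakly acidic conditions that leave the base-sensitive α-acetoxy ketone, the enone and the isopropenyl group intact.

Step 16
Reactants: 22 (1S,3R,5S,9S,10R)-9-(acetyloxy)-1-hydroxy-6,10-dimethyl-3-(prop-1-en-2-yl)spiro[4.5]dec-6-en-8-one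
Product: 23 (1S,3R,5S,9S,10R)-9-(acetyloxy)-6,10-dimethyl-8-oxo-3-(prop-1-en-2-yl)spiro[4.5]dec-6-en-1-yl 3-methylbut-2-enoate (CNP0218315.1)
Conditions: 3-methylbut-2-enoic acid, 2,4,6-trichlorobenzoyl chloride, Et3N, toluene, rt; then 22, DMAP, toluene, rt → 40 °C
Reagents that add atoms: 3-methylbut-2-enoic acid, CC(C)=CC(=O)O
Why: Yamaguchi esterification through the mixed anhydride and the acylpyridinium ion, forceful enough for the hindered C1 alcohol and suited to α,β-unsaturated acids without deconjugation (a risk with the acid chloride and triethylamine through the vinylketene); no stereocentre is touched.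

Compound list
1 | (R)-limonene, (4R)-1-methyl-4-(prop-1-en-2-yl)cyclohex-1-ene | CC1=CC[C@@H](CC1)C(C)=C | starting material
2 | (5R)-7-hydroperoxy-7-methoxy-5-(prop-1-en-2-yl)heptan-2-one (C7 epimers) | COC(OO)C[C@@H](CCC(C)=O)C(C)=C | intermediate (not isolated)
3 | methyl (3R)-6-oxo-3-(prop-1-en-2-yl)heptanoate | COC(=O)C[C@@H](CCC(C)=O)C(C)=C | intermediate
4 | (3R)-3-(prop-1-en-2-yl)hexanedioic acid | OC(=O)C[C@@H](CCC(O)=O)C(C)=C | intermediate
5 | diallyl (3R)-3-(prop-1-en-2-yl)hexanedioate | C=CCOC(=O)C[C@@H](CCC(=O)OCC=C)C(C)=C | intermediate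
6 | allyl (4R)-2-oxo-4-(prop-1-en-2-yl)cyclopentane-1-carboxylate (C1 epimers and enol) | C=C(C)[C@H]1CC(=O)C(C1)C(=O)OCC=C | intermediate
7 | (E)-but-2-enal | C/C=C/C=O | starting material
8 | allyl (1R,4R)-2-oxo-1-[(2S)-4-oxobutan-2-yl]-4-(prop-1-en-2-yl)cyclopentane-1-carboxylate | C=C(C)[C@H]1CC(=O)[C@](C1)(C(=O)OCC=C)[C@@H](C)CC=O | intermediate
9 | 1-propynylmagnesium bromide | CC#C[Mg]Br | starting material
10 | allyl (1R,4R)-1-[(2S,4RS)-4-hydroxyhept-5-yn-2-yl]-2-oxo-4-(prop-1-en-2-yl)cyclopentane-1-carboxylate | C=C(C)[C@H]1CC(=O)[C@](C1)(C(=O)OCC=C)[C@@H](C)CC(O)C#CC | intermediate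
11 | allyl (1R,2S,4R)-2-hydroxy-1-[(2S,4RS)-4-hydroxyhept-5-yn-2-yl]-4-(prop-1-en-2-yl)cyclopentane-1-carboxylate | C=C(C)[C@H]1C[C@H](O)[C@](C1)(C(=O)OCC=C)[C@@H](C)CC(O)C#CC | intermediate
12 | allyl (1R,2S,4R)-2-hydroxy-1-[(2S)-4-oxohept-5-yn-2-yl]-4-(prop-1-en-2-yl)cyclopentane-1-carboxylate | C=C(C)[C@H]1C[C@H](O)[C@](C1)(C(=O)OCC=C)[C@@H](C)CC(=O)C#CC | intermediate
13 | allyl (1R,2S,4R)-2-[(tert-butyldimethylsilyl)oxy]-1-[(2S)-4-oxohept-5-yn-2-yl]-4-(prop-1-en-2-yl)cyclopentane-1-carboxylate | C=C(C)[C@H]1C[C@H](O[Si](C)(C)C(C)(C)C)[C@](C1)(C(=O)OCC=C)[C@@H](C)CC(=O)C#CC | intermediate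
14 | (1R,2S,4R)-2-[(tert-butyldimethylsilyl)oxy]-1-[(2S)-4-oxohept-5-yn-2-yl]-4-(prop-1-en-2-yl)cyclopentane-1-carboxylic acid | C=C(C)[C@H]1C[C@H](O[Si](C)(C)C(C)(C)C)[C@](C1)(C(=O)O)[C@@H](C)CC(=O)C#CC | intermediate
15 | N-hydroxyphthalimide | O=C1c2ccccc2C(=O)N1O | starting material
16 | 1,3-dioxoisoindolin-2-yl (1R,2S,4R)-2-[(tert-butyldimethylsilyl)oxy]-1-[(2S)-4-oxohept-5-yn-2-yl]-4-(prop-1-en-2-yl)cyclopentane-1-carboxylate | C=C(C)[C@H]1C[C@H](O[Si](C)(C)C(C)(C)C)[C@](C1)(C(=O)ON2C(=O)c3ccccc3C2=O)[C@@H](C)CC(=O)C#CC | intermediate (key-step precursor)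
17 | (2S,4R)-2-[(tert-butyldimethylsilyl)oxy]-1-[(2S)-4-oxohept-5-yn-2-yl]-4-(prop-1-en-2-yl)cyclopentyl radical | C=C(C)[C@H]1C[C@H](O[Si](C)(C)C(C)(C)C)[C](C1)[C@@H](C)CC(=O)C#CC | intermediate (not isolated)
18 | (1S,3R,5S,10S)-1-[(tert-butyldimethylsilyl)oxy]-6,10-dimethyl-3-(prop-1-en-2-yl)spiro[4.5]dec-6-en-8-one | C=C(C)[C@H]1C[C@H](O[Si](C)(C)C(C)(C)C)[C@]2(C1)C(C)=CC(=O)C[C@@H]2C | intermediate (key-step product)
19 | sodium 8,9-dienolate of 18 (enolate C8=C9, O–Na on C8) | C=C(C)[C@H]1C[C@H](O[Si](C)(C)C(C)(C)C)[C@]2(C1)C(C)=CC(O[Na])=C[C@@H]2C | intermediate (not isolated)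
20 | (1S,3R,5S,9S,10R)-1-[(tert-butyldimethylsilyl)oxy]-9-hydroxy-6,10-dimethyl-3-(prop-1-en-2-yl)spiro[4.5]dec-6-en-8-one | C=C(C)[C@H]1C[C@H](O[Si](C)(C)C(C)(C)C)[C@]2(C1)C(C)=CC(=O)[C@@H](O)[C@@H]2C | intermediate
21 | (1S,3R,5S,9S,10R)-9-(acetyloxy)-1-[(tert-butyldimethylsilyl)oxy]-6,10-dimethyl-3-(prop-1-en-2-yl)spiro[4.5]dec-6-en-8-one | C=C(C)[C@H]1C[C@H](O[Si](C)(C)C(C)(C)C)[C@]2(C1)C(C)=CC(=O)[C@@H](OC(C)=O)[C@@H]2C | intermediate
22 | (1S,3R,5S,9S,10R)-9-(acetyloxy)-1-hydroxy-6,10-dimethyl-3-(prop-1-en-2-yl)spiro[4.5]dec-6-en-8-one | C=C(C)[C@H]1C[C@H](O)[C@]2(C1)C(C)=CC(=O)[C@@H](OC(C)=O)[C@@H]2C | intermediate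
23 | (1S,3R,5S,9S,10R)-9-(acetyloxy)-6,10-dimethyl-8-oxo-3-(prop-1-en-2-yl)spiro[4.5]dec-6-en-1-yl 3-methylbut-2-enoate | C=C(C)[C@H]1C[C@H](OC(=O)C=C(C)C)[C@]2(C1)C(C)=CC(=O)[C@@H](OC(C)=O)[C@@H]2C | target

Total step count: 16. Longest linear sequence: 16 steps from (R)-limonene; all other components are commercial.

Steps most likely to fail

Step 12 (key step). The ynone may be reduced at the cathode in competition with the ester, the tertiary radical may be reduced before it cyclises (with loss of silyloxide), or the planar radical may show too little facial discrimination. The fallback sets out from acid 14 and comes back at 18, bypassing 16. The free acid is decarboxylated oxidatively by visible-light photoredox catalysis (Ir[dF(CF3)ppy]2(dtbbpy)PF6 1 mol %, K2HPO4, DMF, blue LEDs, rt), the established decarboxylative conjugate addition of carboxylic acids to electron-poor π-systems. The same C5 radical forms in a homogeneous, redox-neutral cycle: the reduced photocatalyst returns the electron to the α-keto vinyl radical, so no electrode potential has to distinguish ester from ynone. The silyloxy group still directs the bond to the anti face. No new compound is made (F0).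

Step 13. Enolisation may turn toward the C6 methyl group instead of C9, the enolate may be captured by the sulfonimine by-product, or facial selectivity at C9 may be poor. The fallback sets out from 18 and comes back at 21, bypassing 20. The enone is acetoxylated directly with Mn(OAc)3 in refluxing benzene, a Mn(III)-enolate/radical oxidation specific for the α′-position of conjugated enones that installs the acetate in one operation, normally trans to a neighbouring substituent. Because C9 is enolisable, any cis material can be equilibrated to the trans epimer with a mild amine base. No new compound is made (F0).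

Step 7. Hydride transfer to the hindered α-quaternary ketone may be slow, or catalyst control may erode where it opposes the substrate bias. The fallback sets out from 10 and comes back at 11. Reagent control is given up for substrate control: the epimers of 10 at the quaternary carbon are separated by chromatography (the carbinol epimers stay mixed), and the major one is reduced with NaBH4/CeCl3 in MeOH at −40 °C. Hydride enters anti to the branched side chain on the neighbouring quaternary carbon and so gives the same (2S)-alcohol. No new compound is made (F0).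

Further compounds
F0 | step 12 | none | none
F0 | step 13 | none | none
F0 | step 7 | none | none
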